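**Retrosynthetic overview**
1. Target 20 comes from (Z)-iodoalkene 18 (Stille coupling), made from C12 aldehyde 17 (Stork–Zhao olefination); O6, O7 and O8 all derive from one C7 ketone (two Rubottom oxidations, axial hydride reduction, acetylation).
2. The C7 ketone comes from a Dauben 1,3-transposition of the C9 allyl carbinol of trans-fused enone 6; a dissolving-metal step then sets C9–H, frees the C7–C8 enolate and removes the sulfone.
3. Ring B is present from the start: (S)-carvone supplies C5–C10 with the C5 stereocentre; methylation and 2-sulfonylallylation anti to the isopropenyl group build the quaternary C10 (the arm is C1–C3).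
4. Ring A is closed last, in step 3, through the C3–C4 bond: hydrogen-atom transfer to the isopropenyl CH2 gives the C4 tertiary radical, which adds 6-endo to the vinyl sulfone.
5. Enabling feature: C4 of ring A is a quaternary gem-dimethyl carbon bonded to the ring-fusion carbon C5 of ring B, i.e. a masked isopropenyl group (C4=CH2 plus one methyl); C5 and C10 are already sp3 and trans-disposed, so the closure keeps the trans fusion.

Key step: step 3

Remark: ring atoms carry labdane numbers (C1–C10); in the bicyclic compounds 5-H, 9-H, 6-O and 8-O are anti and 7-O and the C8 methyl are syn to the C10 methyl, as in the target; 3-bromo-2-(phenylsulfonyl)prop-1-ene is taken to be a purchasable allylating reagent.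

Step 1
Reactants: 1 (S)-(+)-carvone
Product: 3 (5S,6RS)-2,6-dimethyl-5-(prop-1-en-2-yl)cyclohex-2-en-1-one (6-methylcarvone), via lithium dienolate 2 (not isolated)
Conditions: LiN(iPr)2, THF, −78 °C; MeI, −78 to −20 °C
Reagents that add atoms: iodomethane, CI
Why: Kinetic deprotonation at the alpha-prime carbon (C10) gives the cross-conjugated enolate, which is methylated in an SN2 enolate alkylation; the C10 configuration need not be controlled here because C10 is enolised again in step 2.

Step 2
Reactants: 3 6-methylcarvone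
Product: 5 (5R,6R)-2,6-dimethyl-6-[2-(phenylsulfonyl)prop-2-en-1-yl]-5-(prop-1-en-2-yl)cyclohex-2-en-1-one, via lithium enolate 4 (not isolated)
Conditions: LiN(iPr)2, THF, −78 °C; 3-bromo-2-(phenylsulfonyl)prop-1-ene, −78 to 0 °C
Reagents that add atoms: 3-bromo-2-(phenylsulfonyl)prop-1-ene, C=C(CBr)S(=O)(=O)c1ccccc1
Why: Enolate allylation (SN2 or SN2' displacement of bromide, both giving the same product) should occur anti to the neighbouring isopropenyl group at C5, which sets the quaternary C10 with its methyl cis and the three-carbon arm trans to the C5 substituent, i.e. the trans ring fusion of the target.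

Step 3
Reactants: 5 sulfonylallyl carvone (cyclisation precursor)
Product: 6 4,4,8,10-tetramethyl-2-(phenylsulfonyl)-trans-decal-7-en-9-one (C2 epimers)
Conditions: Fe(acac)3 (0.3 equiv), PhSiH3, EtOH/HOCH2CH2OH 5:1, 60 °C, 0.02 M
Reagents that add atoms: none
Why: The iron hydride formed from Fe(acac)3 and PhSiH3 transfers a hydrogen atom to the CH2 terminus of the isopropenyl group, which turns that CH2 into the second C4 methyl and leaves a nucleophilic tertiary radical at C4; this radical adds to the unsubstituted terminus C3 of the 2-sulfonylallyl arm, and the alpha-sulfonyl radical at C2 is then reduced and protonated by the alcohol. The closest known reaction type is the metal-hydride HAT-initiated reductive olefin coupling (Mukaiyama-type HAT followed by Giese addition to a vinyl sulfone), run here intramolecularly. Ring A is closed in the 6-endo-trig mode through the C3–C4 bond; the 5-exo alternative would attack the sulfonyl-bearing C2 and give an unstabilised primary radical. No lasting stereocentre is created (C2 forms as a mixture and loses its sulfonyl group in step 6); the trans fusion is carried over because C5 (from carvone) and C10 (from step 2) are sp3 centres holding the two reacting arms trans-diequatorial. The step needs HAT to the electron-rich 1,1-disubstituted alkene rather than to the enone or vinyl sulfone, which the polarity of the iron hydride should secure, and it needs cyclisation to outrun reduction of the radical, which the acceptor strength of the vinyl sulfone and high dilution should secure.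

Step 4
Reactants: 6 trans-fused sulfonyl enone
Product: 7 9-allyl-4,4,8,10-tetramethyl-2-(phenylsulfonyl)-trans-decal-7-en-9-ol (C2 and C9 epimers)
Conditions: CH2=CHCH2MgBr, CeCl3, THF, −78 °C; aq. NH4Cl
Reagents that add atoms: allylmagnesium bromide, C=CC[Mg]Br
Why: Organocerium-mediated 1,2-addition (Grignard addition) of the allyl group to the hindered C9 carbonyl brings in C11 and C12 plus one carbon that is cut off in step 11; the reagent is too weakly basic to deprotonate next to the sulfone, and the carbinol configuration is irrelevant because C9 becomes sp2 in step 5.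

Step 5
Reactants: 7 tertiary allylic alcohol
Product: 8 9-allyl-4,4,8,10-tetramethyl-2-(phenylsulfonyl)-trans-decal-8-en-7-one (C2 epimers)
Conditions: pyridinium chlorochromate (C5H5NH[CrO3Cl]), 4 Å MS, CH2Cl2, rt
Reagents that add atoms: pyridinium chlorochromate, [O-][Cr](=O)(=O)Cl.c1cc[nH+]cc1
Why: Dauben oxidative 1,3-transposition: the tertiary allylic chromate ester undergoes a [3,3] shift to C7 and is oxidised there, which moves the carbonyl to C7 and leaves the allyl group on the C8=C9 double bond.

Step 6
Reactants: 8 transposed enone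
Product: 10 9-allyl-4,4,8,10-tetramethyl-7-(triethylsilyloxy)-trans-decal-7-ene, via lithium enolate 9 (not isolated)
Conditions: Li, NH3(l)/THF, t-BuOH (1 equiv), −78 °C; isoprene; NH3 evaporated; Et3SiCl, Et3N, THF, −78 to 0 °C
Reagents that add atoms: chlorotriethylsilane, CC[Si](Cl)(CC)CC
Why: Dissolving-metal (Birch-type) enone reduction should protonate C9 axially, anti to the C10 methyl, so that the side chain ends equatorial, and gives the C7–C8 enolate regiospecifically for O-silylation (reductive silylation), while the same electrons cleave the C2–sulfonyl bond (reductive desulfonylation) and remove the activating group.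

Step 7
Reactants: 10 silyl enol ether
Product: 11 9-allyl-4,4,8,10-tetramethyl-8-(triethylsilyloxy)-trans-decalin-7-one
Conditions: mCPBA, NaHCO3, CH2Cl2, −20 °C
Reagents that add atoms: 3-chloroperoxybenzoic acid, OOC(=O)c1cccc(Cl)c1
Why: Rubottom oxidation: the electron-rich tetrasubstituted silyl enol ether should be epoxidised much faster than the terminal alkene and from the face opposite the axial C10 methyl, and the silyl group shifts to the new C8 oxygen, leaving the C8 methyl axial.

Step 8
Reactants: 11 C8 silyloxy ketone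
Product: 13 9-allyl-4,4,8,10-tetramethyl-6,8-bis(triethylsilyloxy)-trans-decalin-7-one, via bis-silyl enol ether 12 (not isolated)
Conditions: Et3SiOTf, Et3N, CH2Cl2, 0 °C; then mCPBA, NaHCO3, CH2Cl2, −20 °C
Reagents that add atoms: triethylsilyl trifluoromethanesulfonate, CC[Si](CC)(CC)OS(=O)(=O)C(F)(F)F; 3-chloroperoxybenzoic acid, OOC(=O)c1cccc(Cl)c1
Why: Soft enolisation can go only towards C6 because C8 is quaternary, and the second Rubottom oxidation should deliver oxygen to C6 from the face opposite the axial methyl groups at C4, C8 and C10, so that the C6 silyloxy group is equatorial.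

Step 9
Reactants: 13 bis-silyloxy ketone
Product: 14 9-allyl-4,4,8,10-tetramethyl-6,8-bis(triethylsilyloxy)-trans-decalin-7-ol
Conditions: NaBH4, MeOH/THF, 0 °C to rt
Reagents that add atoms: none
Why: Hydride reduction of the ketone by axial attack, on the face away from the axial C8 methyl, should give the equatorial C7 alcohol, trans to both neighbouring oxygens.

Step 10
Reactants: 14 C7 alcohol
Product: 15 9-allyl-4,4,8,10-tetramethyl-6,8-bis(triethylsilyloxy)-trans-decalin-7-yl acetate
Conditions: Ac2O, DMAP, pyridine, 40 °C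
Reagents that add atoms: acetic anhydride, CC(=O)OC(C)=O
Why: DMAP-catalysed acylation of the only free hydroxyl places the acetate on O7 without any selectivity problem, since O6 and O8 are silylated.

Step 11
Reactants: 15 acetate
Product: 17 2-[7-acetoxy-4,4,8,10-tetramethyl-6,8-bis(triethylsilyloxy)-trans-decalin-9-yl]acetaldehyde, via ozonide 16 (not isolated)
Conditions: O3, CH2Cl2, −78 °C; PPh3, −78 °C to rt
Reagents that add atoms: ozone, [O-][O+]=O
Why: Ozonolysis with reductive work-up cleaves the only alkene left in the molecule to the C12 aldehyde.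

Step 12
Reactants: 17 C12 aldehyde
Product: 18 9-[(2Z)-3-iodobut-2-en-1-yl]-4,4,8,10-tetramethyl-6,8-bis(triethylsilyloxy)-trans-decalin-7-yl acetate
Conditions: EtPPh3I, n-BuLi, THF, rt; I2, −78 °C; NaN(SiMe3)2, −20 °C; then 17, −78 °C
Reagents that add atoms: ethyltriphenylphosphonium iodide, CC[P+](c1ccccc1)(c1ccccc1)c1ccccc1.[I-]; iodine, II
Why: Stork–Zhao olefination: the non-stabilised alpha-iodo ylide reacts under kinetic control through the cis oxaphosphetane and should place iodine cis to C11, i.e. give the (Z)-iodoalkene.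

Step 13
Reactants: 18 (Z)-iodoalkene
Product: 19 9-[(2Z)-3-methylpenta-2,4-dien-1-yl]-4,4,8,10-tetramethyl-6,8-bis(triethylsilyloxy)-trans-decalin-7-yl acetate
Conditions: CH2=CHSnBu3, Pd2(dba)3 (cat.), AsPh3, CuI, NMP, rt
Reagents that add atoms: tributyl(vinyl)stannane, C=C[Sn](CCCC)(CCCC)CCCC
Why: Stille coupling replaces iodine by vinyl with retention of the alkene geometry, giving the (12Z)-diene under neutral conditions that spare the acetate and the silyl ethers.

Step 14
Reactants: 19 bis-silyl ether of the target
Product: 20 target CNP0225877.2, (5R,6S,7R,8R,9S,10R,12Z)-6,8-dihydroxylabda-12,14-dien-7-yl acetate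
Conditions: HF·pyridine, pyridine, THF, 0 °C to rt
Reagents that add atoms: none
Why: Fluoride-mediated desilylation under buffered, weakly acidic conditions should remove both triethylsilyl groups without the base-promoted acetyl migration from O7 to a neighbouring oxygen and without isomerising the diene.

**Compound list**
1 | (S)-(+)-carvone, (5S)-2-methyl-5-(prop-1-en-2-yl)cyclohex-2-en-1-one | CC1=CC[C@@H](CC1=O)C(C)=C | starting material
2 | lithium dienolate of 1 (O–C9=C10, cross-conjugated) | [Li+].[O-]C1=C[C@@H](C(C)=C)CC=C1C | intermediate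
3 | 6-methylcarvone, (5S,6RS)-2,6-dimethyl-5-(prop-1-en-2-yl)cyclohex-2-en-1-one | CC1=CC[C@@H](C(C)C1=O)C(C)=C | intermediate
4 | lithium enolate of 3 (O–C9=C10) | [Li+].[O-]C1=C(C)[C@@H](C(C)=C)CC=C1C | intermediate
5 | (5R,6R)-2,6-dimethyl-6-[2-(phenylsulfonyl)prop-2-en-1-yl]-5-(prop-1-en-2-yl)cyclohex-2-en-1-one; sulfonylallyl arm trans, methyl cis to isopropenyl | C=C(S(=O)(=O)c1ccccc1)C[C@@]2(C)C(=O)C(C)=CC[C@@H]2C(C)=C | intermediate
6 | 4,4,8,10-tetramethyl-2-(phenylsulfonyl)-trans-decal-7-en-9-one (C2 epimers) | O=C1C(C)=CC[C@@H]2C(C)(C)CC(S(=O)(=O)c3ccccc3)C[C@]21C | intermediate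
7 | 9-allyl-4,4,8,10-tetramethyl-2-(phenylsulfonyl)-trans-decal-7-en-9-ol (C2 and C9 epimers) | C=CCC1(O)C(C)=CC[C@@H]2C(C)(C)CC(S(=O)(=O)c3ccccc3)C[C@]21C | intermediate
8 | 9-allyl-4,4,8,10-tetramethyl-2-(phenylsulfonyl)-trans-decal-8-en-7-one (C2 epimers) | C=CCC1=C(C)C(=O)C[C@@H]2C(C)(C)CC(S(=O)(=O)c3ccccc3)C[C@]21C | intermediate
9 | lithium C7–C8 enolate of 9-allyl-4,4,8,10-tetramethyl-trans-decalin-7-one | C=CC[C@@H]1C(C)=C([O-])C[C@@H]2C(C)(C)CCC[C@]21C.[Li+] | intermediate
10 | 9-allyl-4,4,8,10-tetramethyl-7-(triethylsilyloxy)-trans-decal-7-ene | C=CC[C@@H]1C(C)=C(O[Si](CC)(CC)CC)C[C@@H]2C(C)(C)CCC[C@]21C | intermediate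
11 | 9-allyl-4,4,8,10-tetramethyl-8-(triethylsilyloxy)-trans-decalin-7-one | C=CC[C@@H]1[C@@](C)(O[Si](CC)(CC)CC)C(=O)C[C@@H]2C(C)(C)CCC[C@]21C | intermediate
12 | 9-allyl-4,4,8,10-tetramethyl-7,8-bis(triethylsilyloxy)-trans-decal-6-ene | C=CC[C@@H]1[C@@](C)(O[Si](CC)(CC)CC)C(O[Si](CC)(CC)CC)=C[C@@H]2C(C)(C)CCC[C@]21C | intermediate
13 | 9-allyl-4,4,8,10-tetramethyl-6,8-bis(triethylsilyloxy)-trans-decalin-7-one | C=CC[C@@H]1[C@@](C)(O[Si](CC)(CC)CC)C(=O)[C@@H](O[Si](CC)(CC)CC)[C@@H]2C(C)(C)CCC[C@]21C | intermediate
14 | 9-allyl-4,4,8,10-tetramethyl-6,8-bis(triethylsilyloxy)-trans-decalin-7-ol | C=CC[C@@H]1[C@@](C)(O[Si](CC)(CC)CC)[C@H](O)[C@@H](O[Si](CC)(CC)CC)[C@@H]2C(C)(C)CCC[C@]21C | intermediate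
15 | 9-allyl-4,4,8,10-tetramethyl-6,8-bis(triethylsilyloxy)-trans-decalin-7-yl acetate | C=CC[C@@H]1[C@@](C)(O[Si](CC)(CC)CC)[C@H](OC(C)=O)[C@@H](O[Si](CC)(CC)CC)[C@@H]2C(C)(C)CCC[C@]21C | intermediate
16 | ozonide of 15 (3-substituted 1,2,4-trioxolane, epimers at the trioxolane carbon) | C1OOC(C[C@@H]2[C@@](C)(O[Si](CC)(CC)CC)[C@H](OC(C)=O)[C@@H](O[Si](CC)(CC)CC)[C@@H]3C(C)(C)CCC[C@]32C)O1 | intermediate
17 | 2-[7-acetoxy-4,4,8,10-tetramethyl-6,8-bis(triethylsilyloxy)-trans-decalin-9-yl]acetaldehyde | O=CC[C@@H]1[C@@](C)(O[Si](CC)(CC)CC)[C@H](OC(C)=O)[C@@H](O[Si](CC)(CC)CC)[C@@H]2C(C)(C)CCC[C@]21C | intermediate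
18 | 9-[(2Z)-3-iodobut-2-en-1-yl]-4,4,8,10-tetramethyl-6,8-bis(triethylsilyloxy)-trans-decalin-7-yl acetate | I/C(C)=C\C[C@@H]1[C@@](C)(O[Si](CC)(CC)CC)[C@H](OC(C)=O)[C@@H](O[Si](CC)(CC)CC)[C@@H]2C(C)(C)CCC[C@]21C | intermediate
19 | 9-[(2Z)-3-methylpenta-2,4-dien-1-yl]-4,4,8,10-tetramethyl-6,8-bis(triethylsilyloxy)-trans-decalin-7-yl acetate | C=C/C(C)=C\C[C@@H]1[C@@](C)(O[Si](CC)(CC)CC)[C@H](OC(C)=O)[C@@H](O[Si](CC)(CC)CC)[C@@H]2C(C)(C)CCC[C@]21C | intermediate
20 | CNP0225877.2, (5R,6S,7R,8R,9S,10R,12Z)-6,8-dihydroxylabda-12,14-dien-7-yl acetate | C=C/C(C)=C\C[C@@H]1[C@@](C)(O)[C@H](OC(C)=O)[C@@H](O)[C@@H]2C(C)(C)CCC[C@]21C | target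

**Step count**
Total: 14 steps. Longest linear sequence: 14 steps, from 1.

**Steps most likely to fail**

Step 3 (radical closure of ring A). The C4 radical may be reduced by the iron hydride, or lose a hydrogen atom again, before it reaches C3, so that the isopropenyl group is only hydrogenated or isomerised. The fallback makes the same radical by halogen abstraction in a stannane chain, where the hydrogen donor can be kept scarce. It sets out from 5: Markovnikov hydrobromination (HBr in AcOH, CH2Cl2, 0 °C) should give the tertiary bromide F1, and slow addition of Bu3SnH with AIBN in benzene at 80 °C should then bring about the same 6-endo Giese cyclisation. The route is rejoined at 6.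

Step 6 (reduction, desulfonylation and enolate trapping in one flask). Proton transfer may quench or equilibrate the C7–C8 enolate before it is silylated, and cleavage of the C–S bond may stay incomplete. The fallback gives up the trapping and oxidises a thermodynamic enolate instead. It sets out from 8: Li/NH3 followed by an NH4Cl quench should give the saturated, sulfone-free ketone F2. Autoxidation under equilibrating base (KOt-Bu, O2, P(OEt)3, t-BuOH/THF, −20 °C) should then hydroxylate the more substituted alpha carbon C8 from the face opposite the C10 methyl and give the tertiary hydroxy ketone F3. With excess Et3SiOTf and Et3N, as in the first stage of step 8, F3 is silylated on O8 and enolised towards C6, which brings the route back at 12.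

Step 12 (Z-selective iodo-olefination). The alpha-iodo ylide may decompose before it meets the hindered, enolisable aldehyde, and the Z selectivity may erode. The fallback builds the trisubstituted alkene by two stereodefined cross-couplings. It sets out from 17: CBr4 and PPh3 (CH2Cl2, 0 °C) should give the 1,1-dibromoalkene F4 (Corey–Fuchs-type dibromo-olefination). A Negishi coupling with Me2Zn and Pd(PtBu3)2 in THF should replace only the bromine trans to C11 and give the (Z)-2-bromoalkene F5. Stille coupling of F5 with tributyl(vinyl)stannane under the conditions of step 13 brings the route back at 19.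

**Further compounds**
F1 | step 3 | 5-(2-bromopropan-2-yl)-2,6-dimethyl-6-[2-(phenylsulfonyl)prop-2-en-1-yl]cyclohex-2-en-1-one (tertiary bromide, ring configuration as in 5) | C=C(S(=O)(=O)c1ccccc1)C[C@@]2(C)C(=O)C(C)=CC[C@@H]2C(C)(C)Br
F2 | step 6 | 9-allyl-4,4,8,10-tetramethyl-trans-decalin-7-one (C8 methyl mainly equatorial) | C=CC[C@@H]1[C@@H](C)C(=O)C[C@@H]2C(C)(C)CCC[C@]21C
F3 | step 6 | 9-allyl-8-hydroxy-4,4,8,10-tetramethyl-trans-decalin-7-one | C=CC[C@@H]1[C@@](C)(O)C(=O)C[C@@H]2C(C)(C)CCC[C@]21C
F4 | step 12 | 9-(3,3-dibromoprop-2-en-1-yl)-4,4,8,10-tetramethyl-6,8-bis(triethylsilyloxy)-trans-decalin-7-yl acetate | BrC(Br)=CC[C@@H]1[C@@](C)(O[Si](CC)(CC)CC)[C@H](OC(C)=O)[C@@H](O[Si](CC)(CC)CC)[C@@H]2C(C)(C)CCC[C@]21C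
F5 | step 12 | 9-[(2Z)-3-bromobut-2-en-1-yl]-4,4,8,10-tetramethyl-6,8-bis(triethylsilyloxy)-trans-decalin-7-yl acetate | Br/C(C)=C\C[C@@H]1[C@@](C)(O[Si](CC)(CC)CC)[C@H](OC(C)=O)[C@@H](O[Si](CC)(CC)CC)[C@@H]2C(C)(C)CCC[C@]21C
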